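**Plan** (carotenoid numbering: ring C1–C6 with gem-dimethyl C1, stereocentre C2 and C5=C6; chain C7–C15/C15'–C3'; acyclic end C2', C1'; side chain on C2 = C1''–C4'')

1. Cuts: C7=C8 and C7'=C8' (two Wittig reactions on the C20 dialdehyde), C2''=C3'' (Wittig), C2–C1'' at the alkene level (olefination of a C2 ketone, then enantioselective reduction), C3'=C4' (Horner–Wadsworth–Emmons), and in the ring C1–C2 together with C5=C6.
2. Enabling feature: in the cyclohexene the tetrasubstituted C5=C6 bond carries chain carbon C7 on C6 and adjoins the gem-dimethyl carbon C1, and C2 and C5 are 1,4-related. With C7 as an ester, C1=C6 is an isopropylidene phosphonoacetate (acceptor at C1, olefinating carbanion at C6), and C2–C5 is a nitronate/methyl ketone pair.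
3. Forward: the ring is closed first from two acyclic pieces (step 2), then nitro → C2 ketone → exocyclic enal → (R)-C2 → side-chain enoate → ring phosphonium salt. (R)-Lavandulol separately gives the acyclic phosphonium salt.
4. Chain joining: ring salt + C20 dialdehyde, then the acyclic salt; the side-chain ester is reduced to the allylic alcohol last.
5. Stereochemistry: C2 (R) from a catalyst-controlled transfer hydrogenation; C2' (S) from (R)-lavandulol; E-alkenes from stabilised Wittig/Horner–Wadsworth–Emmons reagents and thermal equilibration of the polyene.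

Key step: step 2

Assumption: (R)-(−)-lavandulol 16, crocetin dialdehyde 25 and 5-nitropentan-2-one 4 are taken as purchasable; by-products are written in the neutral form obtained after work-up.

**Step 1**
Reactants: 1 triethyl phosphonoacetate; 2 acetone
Product: 3 ethyl 2-(diethoxyphosphoryl)-3-methylbut-2-enoate
Conditions: TiCl4, N-methylmorpholine, THF, 0 °C → rt
Reagents that add atoms: none
Why: The TiCl4/amine Knoevenagel condensation of phosphonoacetates with ketones is established and should give the alkylidene phosphonoacetate, which has no geometric isomers because both β-substituents are methyl.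

**Step 2**
Reactants: 3 ethyl 2-(diethoxyphosphoryl)-3-methylbut-2-enoate; 4 5-nitropentan-2-one
Product: 6 ethyl 2,6,6-trimethyl-5-nitrocyclohex-1-ene-1-carboxylate (racemic), via phosphonate Michael adduct 5 (not isolated)
Conditions: DBU, LiCl, MeCN, 0 °C → 50 °C
Reagents that add atoms: none
Why: DBU deprotonates only the nitro-activated CH2 of 4, and the nitronate adds in a conjugate sense to the β,β-dimethyl terminus of 3, forming the bond between the quaternary carbon C1 and C2 and leaving the lithium-chelated phosphonoacetate carbanion 5, which condenses with the C5 ketone and expels diethyl phosphate to give the tetrasubstituted C5=C6 alkene. The closest known reaction type is the domino Michael addition of a nitroalkane to an α-phosphoryl acrylate followed by intramolecular Horner–Wadsworth–Emmons olefination, and conjugate additions of nitronates to β,β-dimethyl acceptors are likewise known. The six-membered ring should close by 6-exo-trig attack of the C6 carbanion on the ketone carbonyl, followed by syn-elimination through the oxaphosphetane. The only new stereocentre, the nitro-bearing C2, forms without control as a racemate and is deliberately erased in step 3. The step needs chemoselectivity (nitronate, not ketone enolate, as donor) and regioselectivity (only C6 may attack the ketone), secured by the acidity gap between CH2NO2 and the methyl ketone and by placing the phosphoryl group on C6. The congested, reversible Michael step should be pulled forward by the irreversible olefination, and the competing aldol of the nitronate onto its own ketone would need a four-membered ring.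

**Step 3**
Reactants: 6 ethyl 2,6,6-trimethyl-5-nitrocyclohex-1-ene-1-carboxylate
Product: 8 ethyl 2,6,6-trimethyl-5-oxocyclohex-1-ene-1-carboxylate, via sodium nitronate 7 (not isolated)
Conditions: NaOEt, EtOH, 0 °C; then aq. TiCl3, NH4OAc, rt
Reagents that add atoms: water, O
Why: In this reductive Nef reaction the nitronate should be reduced by TiCl3 to the imine and hydrolysed in the buffered medium to the ketone, the quaternary C1 preventing conjugation with the enoate, and the uncontrolled stereocentre disappears.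

**Step 4**
Reactants: 8 ethyl 2,6,6-trimethyl-5-oxocyclohex-1-ene-1-carboxylate; 9 diethyl (cyanomethyl)phosphonate
Product: 10 ethyl (5E)-5-(cyanomethylidene)-2,6,6-trimethylcyclohex-1-ene-1-carboxylate
Conditions: NaH, THF, 0 °C → 65 °C
Reagents that add atoms: none
Why: Horner–Wadsworth–Emmons olefination with the small cyanomethylphosphonate anion is known on α,α-dimethylcyclohexanones and should place the nitrile anti to the quaternary carbon (E), although either isomer serves in step 6.

**Step 5**
Reactants: 10 ethyl (5E)-5-(cyanomethylidene)-2,6,6-trimethylcyclohex-1-ene-1-carboxylate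
Product: 11 (2E)-2-[3-(hydroxymethyl)-2,2,4-trimethylcyclohex-3-en-1-ylidene]acetaldehyde
Conditions: i-Bu2AlH (excess), CH2Cl2, −78 °C → −20 °C; aq. tartaric acid work-up
Reagents that add atoms: water, O
Why: i-Bu2AlH should reduce the conjugated nitrile to the aldimine (hydrolysed to the enal on work-up) and the ester to the allylic alcohol, as in the classical nitrile-to-polyenal reductions of retinoid chemistry.

**Step 6**
Reactants: 11 (2E)-2-[3-(hydroxymethyl)-2,2,4-trimethylcyclohex-3-en-1-ylidene]acetaldehyde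
Product: 12 2-[(1R)-3-(hydroxymethyl)-2,2,4-trimethylcyclohex-3-en-1-yl]acetaldehyde
Conditions: (S)-2-tert-butyl-3-methylimidazolidin-4-one·CCl3CO2H (20 mol %), diethyl 2,6-dimethyl-1,4-dihydropyridine-3,5-dicarboxylate, CHCl3, −30 °C
Reagents that add atoms: none
Why: Iminium-catalysed transfer hydrogenation of β,β-disubstituted enals is enantioconvergent for E and Z isomers, and the size difference between the quaternary C1 and the C3 methylene (comparable to tert-butyl versus methyl) should let the (S)-catalyst deliver hydride to the face that sets C2 as (R).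

**Step 7**
Reactants: 12 2-[(1R)-3-(hydroxymethyl)-2,2,4-trimethylcyclohex-3-en-1-yl]acetaldehyde; 13 methyl 2-(triphenyl-λ5-phosphanylidene)propanoate
Product: 14 methyl (2E)-4-[(1R)-3-(hydroxymethyl)-2,2,4-trimethylcyclohex-3-en-1-yl]-2-methylbut-2-enoate
Conditions: CH2Cl2, rt → 40 °C
Reagents that add atoms: none
Why: The Wittig reaction of a stabilised ylide should give the (E)-trisubstituted enoate, and the stereocentre is β to the aldehyde and cannot epimerise.

**Step 8**
Reactants: 14 methyl (2E)-4-[(1R)-3-(hydroxymethyl)-2,2,4-trimethylcyclohex-3-en-1-yl]-2-methylbut-2-enoate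
Product: 15 {[(5R)-5-[(2E)-4-methoxy-3-methyl-4-oxobut-2-en-1-yl]-2,6,6-trimethylcyclohex-1-en-1-yl]methyl}(triphenyl)phosphonium bromide
Conditions: PPh3·HBr, MeOH, rt
Reagents that add atoms: triphenylphosphine hydrobromide, [Br-].[PH+](c1ccccc1)(c1ccccc1)c1ccccc1
Why: Cyclogeraniol-type allylic alcohols ionise with PPh3·HBr and the allyl cation should be captured by PPh3 at the primary terminus, the usual entry to carotenoid Wittig salts, while the enoate is inert.

**Step 9**
Reactants: 16 (R)-lavandulol, (2R)-5-methyl-2-(prop-1-en-2-yl)hex-4-en-1-ol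
Product: 18 (2S)-2-(2-hydroxypropan-2-yl)-5-methylhex-4-en-1-ol, via organomercury acetate 17 (not isolated)
Conditions: Hg(OAc)2 (1.0 equiv), THF/H2O, 0 °C; then NaBH4, aq. NaOH, 0 °C
Reagents that add atoms: water, O
Why: In oxymercuration–demercuration a 1,1-disubstituted alkene reacts much faster than a trisubstituted one (as in the selective hydration of limonene to α-terpineol), so Markovnikov hydration should occur at the isopropenyl group only and leave the stereocentre untouched.

**Step 10**
Reactants: 18 (2S)-2-(2-hydroxypropan-2-yl)-5-methylhex-4-en-1-ol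
Product: 19 trimethyl({(2S)-5-methyl-2-[2-(trimethylsilyloxy)propan-2-yl]hex-4-en-1-yl}oxy)silane
Conditions: Me3SiCl (2.5 equiv), imidazole, DMF, 0 °C → rt
Reagents that add atoms: chlorotrimethylsilane, C[Si](C)(C)Cl
Why: Exhaustive silylation with the small trimethylsilyl group should cap both the primary and the tertiary hydroxyl, which blocks retro-aldol cleavage at the aldehyde stage.

**Step 11**
Reactants: 19 trimethyl({(2S)-5-methyl-2-[2-(trimethylsilyloxy)propan-2-yl]hex-4-en-1-yl}oxy)silane
Product: 20 (2R)-5-methyl-2-[2-(trimethylsilyloxy)propan-2-yl]hex-4-enal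
Conditions: (COCl)2, DMSO, CH2Cl2, −78 °C → −40 °C; then Et3N, −78 °C → 0 °C
Reagents that add atoms: none
Why: Under Swern conditions primary trimethylsilyl ethers are cleaved and oxidised directly while tertiary ones persist, and low temperature should protect the α-stereocentre of the aldehyde.

**Step 12**
Reactants: 20 (2R)-5-methyl-2-[2-(trimethylsilyloxy)propan-2-yl]hex-4-enal; 21 ethyl (2E)-4-(diethoxyphosphoryl)-3-methylbut-2-enoate (commercial, E major)
Product: 22 ethyl (2E,4E,6S)-3,9-dimethyl-6-[2-(trimethylsilyloxy)propan-2-yl]deca-2,4,8-trienoate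
Conditions: LiN(SiMe3)2, THF, −78 °C → 0 °C
Reagents that add atoms: none
Why: Horner–Wadsworth–Emmons olefination with the stabilised C5 phosphonate anion should form the new C3'=C4' bond E, addition to the aldehyde being faster than its enolisation.

**Step 13**
Reactants: 22 ethyl (2E,4E,6S)-3,9-dimethyl-6-[2-(trimethylsilyloxy)propan-2-yl]deca-2,4,8-trienoate
Product: 23 (2E,4E,6S)-3,9-dimethyl-6-[2-(trimethylsilyloxy)propan-2-yl]deca-2,4,8-trien-1-ol
Conditions: i-Bu2AlH, CH2Cl2, −78 °C; Rochelle salt work-up
Reagents that add atoms: none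
Why: 1,2-Reduction of a dienoate to the dienol with i-Bu2AlH is routine and leaves the silyl ether and the alkenes untouched.

**Step 14**
Reactants: 23 (2E,4E,6S)-3,9-dimethyl-6-[2-(trimethylsilyloxy)propan-2-yl]deca-2,4,8-trien-1-ol
Product: 24 [(2E,4E,6S)-6-(2-hydroxypropan-2-yl)-3,9-dimethyldeca-2,4,8-trien-1-yl](triphenyl)phosphonium bromide
Conditions: PPh3·HBr, MeOH/CH2Cl2, rt
Reagents that add atoms: triphenylphosphine hydrobromide, [Br-].[PH+](c1ccccc1)(c1ccccc1)c1ccccc1
Why: The pentadienyl cation formed from the dienol should be trapped by PPh3 at its primary terminus (standard phosphonium salt formation), the acidic methanol removes the tertiary silyl ether, and C2' is not part of the cation.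

**Step 15**
Reactants: 15 ring phosphonium bromide; 25 crocetin dialdehyde (2.5 equiv)
Product: 27 methyl (2E)-2-methyl-4-{(1R)-2,2,4-trimethyl-3-[(1E,3E,5E,7E,9E,11E,13E,15E)-3,7,12,16-tetramethyl-17-oxoheptadeca-1,3,5,7,9,11,13,15-octaen-1-yl]cyclohex-3-en-1-yl}but-2-enoate, via phosphorus ylide 26 (not isolated)
Conditions: NaN(SiMe3)2 (1.0 equiv), THF, −78 °C; then 25, −78 °C → rt
Reagents that add atoms: none
Why: Wittig condensation of cyclogeranyl-type ylides with the C20 dialdehyde is a classical carotenoid coupling; the excess of dialdehyde should favour mono-olefination, and any 7Z isomer is equilibrated after step 16.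

**Step 16**
Reactants: 27 C35 apo-aldehyde ester; 24 acyclic phosphonium bromide
Product: 29 methyl ester of the target (CO2Me in place of CH2OH at C4''), via ylide alkoxide 28 (not isolated)
Conditions: NaN(SiMe3)2 (2.1 equiv), THF, −78 °C → 0 °C; then 27, → rt; then n-heptane, 80 °C, dark
Reagents that add atoms: none
Why: A second Wittig reaction of the allylic ylide (the tertiary alkoxide is a spectator) should form C7'=C8', and heating should equilibrate the Z isomers of the new double bonds to the all-E polyene.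

**Step 17**
Reactants: 29 methyl ester of the target
Product: 30 target compound
Conditions: i-Bu2AlH (excess), THF/CH2Cl2, −78 °C; Rochelle salt work-up
Reagents that add atoms: none
Why: 1,2-Reduction of the isolated α-methyl enoate with i-Bu2AlH should give the (E)-allylic alcohol, a reduction that polyenes and the free tertiary hydroxyl tolerate.

**Compound list**

1 | triethyl phosphonoacetate | CCOC(=O)CP(=O)(OCC)OCC | starting material
2 | acetone | CC(C)=O | starting material
3 | ethyl 2-(diethoxyphosphoryl)-3-methylbut-2-enoate | CCOC(=O)C(=C(C)C)P(=O)(OCC)OCC | intermediate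
4 | 5-nitropentan-2-one | CC(=O)CCC[N+](=O)[O-] | starting material
5 | ethyl 2-(diethoxyphosphoryl)-3,3-dimethyl-4-nitro-7-oxooctanoate | CCOC(=O)C(P(=O)(OCC)OCC)C(C)(C)C(CCC(C)=O)[N+](=O)[O-] | intermediate (not isolated)
6 | ethyl 2,6,6-trimethyl-5-nitrocyclohex-1-ene-1-carboxylate (racemic) | CCOC(=O)C1=C(C)CCC([N+](=O)[O-])C1(C)C | intermediate
7 | sodium [3-(ethoxycarbonyl)-2,2,4-trimethylcyclohex-3-en-1-ylidene]azinate | CCOC(=O)C1=C(C)CCC(=[N+]([O-])[O-])C1(C)C.[Na+] | intermediate (not isolated)
8 | ethyl 2,6,6-trimethyl-5-oxocyclohex-1-ene-1-carboxylate | CCOC(=O)C1=C(C)CCC(=O)C1(C)C | intermediate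
9 | diethyl (cyanomethyl)phosphonate | CCOP(=O)(CC#N)OCC | starting material
10 | ethyl (5E)-5-(cyanomethylidene)-2,6,6-trimethylcyclohex-1-ene-1-carboxylate | N#C/C=C1/C(C)(C)C(C(=O)OCC)=C(C)CC1 | intermediate
11 | (2E)-2-[3-(hydroxymethyl)-2,2,4-trimethylcyclohex-3-en-1-ylidene]acetaldehyde | O=C/C=C1/C(C)(C)C(CO)=C(C)CC1 | intermediate
12 | 2-[(1R)-3-(hydroxymethyl)-2,2,4-trimethylcyclohex-3-en-1-yl]acetaldehyde | OCC1=C(C)CC[C@H](CC=O)C1(C)C | intermediate
13 | methyl 2-(triphenyl-λ5-phosphanylidene)propanoate | COC(=O)C(C)=P(c1ccccc1)(c1ccccc1)c1ccccc1 | starting material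
14 | methyl (2E)-4-[(1R)-3-(hydroxymethyl)-2,2,4-trimethylcyclohex-3-en-1-yl]-2-methylbut-2-enoate | OCC1=C(C)CC[C@H](C/C=C(\C)C(=O)OC)C1(C)C | intermediate
15 | {[(5R)-5-[(2E)-4-methoxy-3-methyl-4-oxobut-2-en-1-yl]-2,6,6-trimethylcyclohex-1-en-1-yl]methyl}(triphenyl)phosphonium bromide | C([P+](c1ccccc1)(c1ccccc1)c1ccccc1)C1=C(C)CC[C@H](C/C=C(\C)C(=O)OC)C1(C)C.[Br-] | intermediate
16 | (R)-lavandulol, (2R)-5-methyl-2-(prop-1-en-2-yl)hex-4-en-1-ol | CC(C)=CC[C@@H](CO)C(C)=C | starting material
17 | acetoxy[(3S)-2-hydroxy-3-(hydroxymethyl)-2,6-dimethylhept-5-en-1-yl]mercury (epimers at C2) | CC(C)=CC[C@@H](CO)C(C)(O)C[Hg]OC(C)=O | intermediate (not isolated)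
18 | (2S)-2-(2-hydroxypropan-2-yl)-5-methylhex-4-en-1-ol | CC(C)=CC[C@@H](CO)C(C)(C)O | intermediate
19 | trimethyl({(2S)-5-methyl-2-[2-(trimethylsilyloxy)propan-2-yl]hex-4-en-1-yl}oxy)silane | CC(C)=CC[C@@H](CO[Si](C)(C)C)C(C)(C)O[Si](C)(C)C | intermediate
20 | (2R)-5-methyl-2-[2-(trimethylsilyloxy)propan-2-yl]hex-4-enal | CC(C)=CC[C@@H](C=O)C(C)(C)O[Si](C)(C)C | intermediate
21 | ethyl (2E)-4-(diethoxyphosphoryl)-3-methylbut-2-enoate | CCOC(=O)/C=C(\C)CP(=O)(OCC)OCC | starting material
22 | ethyl (2E,4E,6S)-3,9-dimethyl-6-[2-(trimethylsilyloxy)propan-2-yl]deca-2,4,8-trienoate | CC(C)=CC[C@@H](/C=C/C(C)=C/C(=O)OCC)C(C)(C)O[Si](C)(C)C | intermediate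
23 | (2E,4E,6S)-3,9-dimethyl-6-[2-(trimethylsilyloxy)propan-2-yl]deca-2,4,8-trien-1-ol | CC(C)=CC[C@@H](/C=C/C(C)=C/CO)C(C)(C)O[Si](C)(C)C | intermediate
24 | [(2E,4E,6S)-6-(2-hydroxypropan-2-yl)-3,9-dimethyldeca-2,4,8-trien-1-yl](triphenyl)phosphonium bromide | CC(C)=CC[C@@H](/C=C/C(C)=C/C[P+](c1ccccc1)(c1ccccc1)c1ccccc1)C(C)(C)O.[Br-] | intermediate
25 | crocetin dialdehyde, (2E,4E,6E,8E,10E,12E,14E)-2,6,11,15-tetramethylhexadeca-2,4,6,8,10,12,14-heptaenedial | O=C/C(C)=C/C=C/C(C)=C/C=C/C=C(C)/C=C/C=C(C)/C=O | starting material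
26 | methyl (2E)-2-methyl-4-{(1R)-2,2,4-trimethyl-3-[(triphenyl-λ5-phosphanylidene)methyl]cyclohex-3-en-1-yl}but-2-enoate | C(=P(c1ccccc1)(c1ccccc1)c1ccccc1)C1=C(C)CC[C@H](C/C=C(\C)C(=O)OC)C1(C)C | intermediate (not isolated)
27 | methyl (2E)-2-methyl-4-{(1R)-2,2,4-trimethyl-3-[(1E,3E,5E,7E,9E,11E,13E,15E)-3,7,12,16-tetramethyl-17-oxoheptadeca-1,3,5,7,9,11,13,15-octaen-1-yl]cyclohex-3-en-1-yl}but-2-enoate | O=C/C(C)=C/C=C/C(C)=C/C=C/C=C(C)/C=C/C=C(C)/C=C/C1=C(C)CC[C@H](C/C=C(\C)C(=O)OC)C1(C)C | intermediate
28 | sodium 2-[(3S,4E,6E)-6-methyl-1-(3-methylbut-2-en-1-yl)-8-(triphenyl-λ5-phosphanylidene)octa-2,4,6-trien-1-yl... ]propan-2-olate, i.e. the ylide sodium alkoxide derived from 24 | CC(C)=CC[C@@H](/C=C/C(C)=C/C=P(c1ccccc1)(c1ccccc1)c1ccccc1)C(C)(C)[O-].[Na+] | intermediate (not isolated)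
29 | methyl (2E)-4-{(1R)-3-[(1E,3E,5E,7E,9E,11E,13E,15E,17E,19E,21E,23S)-23-(2-hydroxypropan-2-yl)-3,7,12,16,20,26-hexamethylheptacosa-1,3,5,7,9,11,13,15,17,19,21,25-dodecaen-1-yl]-2,2,4-trimethylcyclohex-3-en-1-yl}-2-methylbut-2-enoate | CC(C)=CC[C@@H](/C=C/C(C)=C/C=C/C(C)=C/C=C/C(C)=C/C=C/C=C(C)/C=C/C=C(C)/C=C/C1=C(C)CC[C@H](C/C=C(\C)C(=O)OC)C1(C)C)C(C)(C)O | intermediate
30 | target, (2R,2'S)-configured C50 diol | CC(C)=CC[C@@H](/C=C/C(C)=C/C=C/C(C)=C/C=C/C(C)=C/C=C/C=C(C)/C=C/C=C(C)/C=C/C1=C(C)CC[C@H](C/C=C(\C)CO)C1(C)C)C(C)(C)O | target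

**Totals**

Total step count: 17. Longest linear sequence: 11 steps (steps 1–8, then 15–17).

**Steps most likely to fail**

Step 2. The congested, reversible conjugate addition of the nitronate to the fully substituted β-carbon may be outrun by γ-deprotonation of 3 and by intermolecular nitro-aldol condensation of 4, so that the ring never closes. The fallback takes the ring from a cyclic precursor instead of closing it. It replaces steps 1–3: it sets out from purchased 2,2-dimethylcyclohexane-1,3-dione F1 instead of compounds 3 and 4 and comes back to the route at compound 8. Monoketalisation (ethylene glycol, TsOH, toluene, azeotropic removal of water) should give 6,6-dimethyl-1,4-dioxaspiro[4.5]decan-7-one F2. Methylation of its only enolisable position (LiN(i-Pr)2, THF, −78 °C; MeI) should give 6,6,8-trimethyl-1,4-dioxaspiro[4.5]decan-7-one F3. Enol triflate formation (KN(SiMe3)2, PhNTf2) should give 6,6,8-trimethyl-1,4-dioxaspiro[4.5]dec-7-en-7-yl trifluoromethanesulfonate F4. Ethoxycarbonylation (Pd(OAc)2, PPh3, CO, EtOH, Et3N, DMF) should give ethyl 6,6,8-trimethyl-1,4-dioxaspiro[4.5]dec-7-ene-7-carboxylate F5, and aqueous HCl in acetone removes the ketal to give 8.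

Step 6. Facial discrimination in the hydride transfer to the iminium ion may be poor, and under the acidic ammonium salt the free allylic hydroxyl may add to the iminium ion or ionise. The fallback sets out from compound 10 and comes back at compound 12, by-passing 11. The (E)-nitrile is reduced at the unsaturated nitrile stage by copper hydride catalysis (Cu(OAc)2, a Josiphos-type ferrocenyl diphosphine of the appropriate hand, polymethylhydrosiloxane, t-BuOH, toluene), a known enantioselective conjugate reduction of β,β-disubstituted unsaturated nitriles. This should give ethyl (5R)-5-(cyanomethyl)-2,6,6-trimethylcyclohex-1-ene-1-carboxylate F6. Reduction with i-Bu2AlH and hydrolytic work-up then converts nitrile and ester together into 12.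

Step 15. Condensation of the hindered cyclogeranyl-type ylide with the polyenal may be sluggish, with ylide decomposition and formation of the 7Z alkene. The fallback sets out from compound 14 and comes back at compound 27. Mitsunobu thioetherification with 2-mercaptobenzothiazole (PPh3, diisopropyl azodicarboxylate, THF) should give methyl (2E)-4-{(1R)-3-[(1,3-benzothiazol-2-ylsulfanyl)methyl]-2,2,4-trimethylcyclohex-3-en-1-yl}-2-methylbut-2-enoate F7. Oxidation ((NH4)6Mo7O24, H2O2, EtOH) should give the corresponding sulfone, methyl (2E)-4-{(1R)-3-[(1,3-benzothiazol-2-ylsulfonyl)methyl]-2,2,4-trimethylcyclohex-3-en-1-yl}-2-methylbut-2-enoate F8. Julia–Kocienski olefination of its anion (NaN(SiMe3)2, THF, −78 °C) with excess 25 gives 27.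

**Further compounds**

F1 | step 2 | 2,2-dimethylcyclohexane-1,3-dione (purchased starting point of the fallback) | CC1(C)C(=O)CCCC1=O
F2 | step 2 | 6,6-dimethyl-1,4-dioxaspiro[4.5]decan-7-one | CC1(C)C(=O)CCCC12OCCO2
F3 | step 2 | 6,6,8-trimethyl-1,4-dioxaspiro[4.5]decan-7-one | CC1CCC2(OCCO2)C(C)(C)C1=O
F4 | step 2 | 6,6,8-trimethyl-1,4-dioxaspiro[4.5]dec-7-en-7-yl trifluoromethanesulfonate | CC1=C(OS(=O)(=O)C(F)(F)F)C(C)(C)C2(CC1)OCCO2
F5 | step 2 | ethyl 6,6,8-trimethyl-1,4-dioxaspiro[4.5]dec-7-ene-7-carboxylate | CCOC(=O)C1=C(C)CCC2(OCCO2)C1(C)C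
F6 | step 6 | ethyl (5R)-5-(cyanomethyl)-2,6,6-trimethylcyclohex-1-ene-1-carboxylate | CCOC(=O)C1=C(C)CC[C@H](CC#N)C1(C)C
F7 | step 15 | methyl (2E)-4-{(1R)-3-[(1,3-benzothiazol-2-ylsulfanyl)methyl]-2,2,4-trimethylcyclohex-3-en-1-yl}-2-methylbut-2-enoate | c1ccc2sc(SCC3=C(C)CC[C@H](C/C=C(\C)C(=O)OC)C3(C)C)nc2c1
F8 | step 15 | methyl (2E)-4-{(1R)-3-[(1,3-benzothiazol-2-ylsulfonyl)methyl]-2,2,4-trimethylcyclohex-3-en-1-yl}-2-methylbut-2-enoate | c1ccc2sc(S(=O)(=O)CC3=C(C)CC[C@H](C/C=C(\C)C(=O)OC)C3(C)C)nc2c1
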